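**Plan**
- Enabling feature: C3 of indole B (the 5-hydroxyindole) is bonded to two aryl carbons, C1 of the central ring C and C3a of its own benzo ring. It is therefore a masked diaryl ketone carbon, and C2, a CH on N1, is a masked formamide carbon.
- Retrosynthetic cuts, in order: the two Si–heteroatom bonds; C2=C3 of indole B (giving an ortho-formamido diaryl ketone); N–CHO; the ring C–C3 bond of indole A (Suzuki–Miyaura); the carbonyl–ring C bond (aryllithium plus Weinreb amide).
- Forward order: indole A, ring C and the benzo ring of B are bought intact. Ring C is joined first to the anthranilate carbonyl and then to C3 of indole A. The pyrrole ring of indole B is the only ring built, and low-valent titanium closes it last.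
- One fluoride treatment then frees N1–H of indole A and the C5 phenol of indole B.
- Stereochemistry: the target has no stereocentre and no stereodefined double bond, so nothing has to be set.

Key step: step 9

Assumption: acetic formic anhydride is prepared and distilled beforehand, so it enters step 8 as a defined reagent.

**Step 1**
Reactants: 1 5-hydroxyanthranilic acid
Product: 3 2-amino-5-hydroxy-N-methoxy-N-methylbenzamide, via benzotriazolyl active ester 2 (not isolated)
Conditions: MeNH(OMe)·HCl, EDC·HCl, HOBt, i-Pr2NEt, DMF, 0 °C → rt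
Reagents that add atoms: N,O-dimethylhydroxylamine hydrochloride, CNOC.Cl
Why: Carbodiimide/HOBt amide coupling (Weinreb amide formation), routine for unprotected anthranilic acids: active ester 2 should be taken by the small alpha-effect amine much faster than by the phenol or by the aniline, whose lone pair is tied up by the ortho carbonyl group.

**Step 2**
Reactants: 3 2-amino-5-hydroxy-N-methoxy-N-methylbenzamide
Product: 4 2-amino-N-methoxy-N-methyl-5-(triisopropylsilyloxy)benzamide
Conditions: TIPSCl, imidazole, DMF, rt
Reagents that add atoms: chlorotriisopropylsilane, CC(C)[Si](Cl)(C(C)C)C(C)C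
Why: Imidazole-promoted silylation of a phenol: the O–Si bond forms selectively because the hindered chlorosilane barely touches the deactivated aniline and any N–Si bond would hydrolyse on aqueous work-up.

**Step 3**
Reactants: 5 1,2,4,5-tetramethoxybenzene
Product: 7 1,4-dibromo-2,3,5,6-tetramethoxybenzene, via monobromide 6 (not isolated)
Conditions: Br2 (2 equiv), CH2Cl2, 0 °C → rt
Reagents that add atoms: bromine, BrBr
Why: Electrophilic aromatic bromination: the only two free positions of 5 are each flanked by two methoxy groups and strongly activated, so monobromide 6 should take up the second bromine para to the first with no regiochemical choice.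

**Step 4**
Reactants: 7 1,4-dibromo-2,3,5,6-tetramethoxybenzene; 4 2-amino-N-methoxy-N-methyl-5-(triisopropylsilyloxy)benzamide
Product: 11 (2-amino-5-(triisopropylsilyloxy)phenyl)(4-bromo-2,3,5,6-tetramethoxyphenyl)methanone, via aryllithium 8 (not isolated), via lithium anilide 9 (not isolated), via tetrahedral dilithium adduct 10 (not isolated)
Conditions: 7, n-BuLi (1 equiv), THF, −78 °C; separately 4, n-BuLi (1 equiv), THF, −78 °C; combine, −78 → −20 °C; aq NH4Cl
Reagents that add atoms: none
Why: Bromine–lithium exchange followed by a Weinreb ketone synthesis, a known direct entry to 2-aminobenzophenones from N-lithiated 2-amino Weinreb amides: one equivalent of n-BuLi should stop at monolithio species 8, prior deprotonation to 9 keeps the N–H from quenching it, and chelate 10 holds until the quench so that no second addition can occur.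

**Step 5**
Reactants: 12 6-methoxyindole
Product: 14 6-methoxy-1-(triisopropylsilyl)indole, via sodium indolide 13 (not isolated)
Conditions: NaH, THF, 0 °C; TIPSCl, 0 °C → rt
Reagents that add atoms: chlorotriisopropylsilane, CC(C)[Si](Cl)(C(C)C)C(C)C
Why: N-deprotonation and N-silylation of an indole: sodium indolide 13 reacts at nitrogen with the chlorosilane, and the bulky group installed here later steers the borylation and stabilises the boronate.

**Step 6**
Reactants: 14 6-methoxy-1-(triisopropylsilyl)indole
Product: 15 6-methoxy-3-(4,4,5,5-tetramethyl-1,3,2-dioxaborolan-2-yl)-1-(triisopropylsilyl)indole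
Conditions: [Ir(OMe)(cod)]2 (cat.), dtbpy (cat.), B2pin2 (1 equiv), hexane, 60 °C
Reagents that add atoms: bis(pinacolato)diboron, CC1(C)OB(OC1(C)C)B1OC(C)(C)C(C)(C)O1
Why: Iridium-catalysed aromatic C–H borylation under steric control, known to hit C3 of N-triisopropylsilylindole: the silyl group screens C2 and C7, the methoxy group screens C5 and C7, and the heteroaryl C3–H is inherently more reactive than C4–H.

**Step 7**
Reactants: 11 (2-amino-5-(triisopropylsilyloxy)phenyl)(4-bromo-2,3,5,6-tetramethoxyphenyl)methanone; 15 6-methoxy-3-(4,4,5,5-tetramethyl-1,3,2-dioxaborolan-2-yl)-1-(triisopropylsilyl)indole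
Product: 16 (2-amino-5-(triisopropylsilyloxy)phenyl)(2,3,5,6-tetramethoxy-4-(6-methoxy-1-(triisopropylsilyl)indol-3-yl)phenyl)methanone
Conditions: Pd(OAc)2 (cat.), SPhos (cat.), K3PO4, toluene/H2O, 90 °C
Reagents that add atoms: none
Why: Suzuki–Miyaura coupling: the para ketone eases oxidative addition of zerovalent palladium into the otherwise electron-rich, doubly ortho-substituted C–Br bond, the bulky biarylphosphine is the standard answer to such hindrance, and the hydrogen-bonded aniline is too poor a nucleophile to compete by C–N coupling under phosphate base.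

**Step 8**
Reactants: 16 (2-amino-5-(triisopropylsilyloxy)phenyl)(2,3,5,6-tetramethoxy-4-(6-methoxy-1-(triisopropylsilyl)indol-3-yl)phenyl)methanone
Product: 17 N-(2-(2,3,5,6-tetramethoxy-4-(6-methoxy-1-(triisopropylsilyl)indol-3-yl)benzoyl)-4-(triisopropylsilyloxy)phenyl)formamide
Conditions: HCO2Ac, THF, 0 °C → rt
Reagents that add atoms: acetic formic anhydride, CC(=O)OC=O
Why: N-formylation with a mixed anhydride: the amine attacks the less hindered and more electrophilic formyl carbon, which is reactive enough for the weakly nucleophilic 2-aminobenzophenone nitrogen at a temperature that leaves both silyl groups alone.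

**Step 9**
Reactants: 17 N-(2-(2,3,5,6-tetramethoxy-4-(6-methoxy-1-(triisopropylsilyl)indol-3-yl)benzoyl)-4-(triisopropylsilyloxy)phenyl)formamide
Product: 19 6-methoxy-3-(2,3,5,6-tetramethoxy-4-(5-(triisopropylsilyloxy)-1H-indol-3-yl)phenyl)-1-(triisopropylsilyl)indole, via titanium indoline-2,3-diolate 18 (not isolated)
Conditions: TiCl3, Zn dust, DME, reflux
Reagents that add atoms: none
Why: Zinc reduces TiCl3 to low-valent titanium, which passes two electrons to the more easily reduced diaryl ketone of 17 and binds its oxygen, and the resulting nucleophilic C3 adds to the formamide carbonyl held ortho on the same ring to give diolate 18. A second low-valent titanium centre then strips both oxygens from 18, driven by the strength of the Ti–O bond and by aromatisation, and leaves the C2=C3 double bond of indole B. The closest known reaction is the titanium-induced oxo-amide coupling of 2-acylaminoaryl ketones (Fürstner indole synthesis, a McMurry-type process), which is established for secondary amides with a free N–H and for sterically loaded ketones. The pyrrole ring closes by 5-exo-trig attack of C3 on the formyl carbon, whose oxygen stays outside the new five-membered ring, so C2–C3 is the only new skeletal bond, and the two transient sp3 centres of 18 vanish on deoxygenation, so no stereocentre has to be controlled. The step needs intramolecular ketone–amide coupling to win over pinacol dimerisation and plain reduction of the ketone: the ortho formamide supplies the proximity advantage, and the two methoxy groups flanking the carbonyl on ring C bar the approach of a second ketone. Aryl methyl ethers, the silyl groups and the electron-rich indole A are not reducible by this reagent.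

**Step 10**
Reactants: 19 6-methoxy-3-(2,3,5,6-tetramethoxy-4-(5-(triisopropylsilyloxy)-1H-indol-3-yl)phenyl)-1-(triisopropylsilyl)indole
Product: 20 3-(2,3,5,6-tetramethoxy-4-(6-methoxy-1H-indol-3-yl)phenyl)-1H-indol-5-ol (CNP0234672.0)
Conditions: Bu4NF, AcOH, THF, 0 °C → rt, argon
Reagents that add atoms: none
Why: Fluoride-induced desilylation, driven by the Si–F bond strength, clears the N–Si and the O–Si bond in one operation, and the acetic acid buffer keeps the air-sensitive 5-hydroxyindole from standing as its phenoxide.

**Compound list**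
1 | 5-hydroxyanthranilic acid | Nc1ccc(O)cc1C(=O)O | starting material
2 | benzotriazol-1-yl 2-amino-5-hydroxybenzoate | Nc1ccc(O)cc1C(=O)On1nnc2ccccc21 | intermediate
3 | 2-amino-5-hydroxy-N-methoxy-N-methylbenzamide | CON(C)C(=O)c1cc(O)ccc1N | intermediate
4 | 2-amino-N-methoxy-N-methyl-5-(triisopropylsilyloxy)benzamide | CON(C)C(=O)c1cc(O[Si](C(C)C)(C(C)C)C(C)C)ccc1N | intermediate
5 | 1,2,4,5-tetramethoxybenzene | COc1cc(OC)c(OC)cc1OC | starting material
6 | 1-bromo-2,3,5,6-tetramethoxybenzene | COc1cc(OC)c(OC)c(Br)c1OC | intermediate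
7 | 1,4-dibromo-2,3,5,6-tetramethoxybenzene | COc1c(Br)c(OC)c(OC)c(Br)c1OC | intermediate
8 | 4-bromo-2,3,5,6-tetramethoxyphenyllithium | [Li]c1c(OC)c(OC)c(Br)c(OC)c1OC | intermediate
9 | N-lithio derivative of 4 (lithium anilide) | [Li]Nc1ccc(O[Si](C(C)C)(C(C)C)C(C)C)cc1C(=O)N(C)OC | intermediate
10 | tetrahedral dilithium adduct of 8 and 9 | [Li]OC(N(C)OC)(c1c(OC)c(OC)c(Br)c(OC)c1OC)c1cc(O[Si](C(C)C)(C(C)C)C(C)C)ccc1N[Li] | intermediate
11 | (2-amino-5-(triisopropylsilyloxy)phenyl)(4-bromo-2,3,5,6-tetramethoxyphenyl)methanone | COc1c(Br)c(OC)c(OC)c(C(=O)c2cc(O[Si](C(C)C)(C(C)C)C(C)C)ccc2N)c1OC | intermediate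
12 | 6-methoxyindole | COc1ccc2cc[nH]c2c1 | starting material
13 | sodium 6-methoxyindol-1-ide | COc1ccc2ccn([Na])c2c1 | intermediate
14 | 6-methoxy-1-(triisopropylsilyl)indole | COc1ccc2ccn([Si](C(C)C)(C(C)C)C(C)C)c2c1 | intermediate
15 | 6-methoxy-3-(4,4,5,5-tetramethyl-1,3,2-dioxaborolan-2-yl)-1-(triisopropylsilyl)indole | COc1ccc2c(B3OC(C)(C)C(C)(C)O3)cn([Si](C(C)C)(C(C)C)C(C)C)c2c1 | intermediate
16 | (2-amino-5-(triisopropylsilyloxy)phenyl)(2,3,5,6-tetramethoxy-4-(6-methoxy-1-(triisopropylsilyl)indol-3-yl)phenyl)methanone | COc1ccc2c(-c3c(OC)c(OC)c(C(=O)c4cc(O[Si](C(C)C)(C(C)C)C(C)C)ccc4N)c(OC)c3OC)cn([Si](C(C)C)(C(C)C)C(C)C)c2c1 | intermediate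
17 | N-(2-(2,3,5,6-tetramethoxy-4-(6-methoxy-1-(triisopropylsilyl)indol-3-yl)benzoyl)-4-(triisopropylsilyloxy)phenyl)formamide (key-step precursor) | COc1ccc2c(-c3c(OC)c(OC)c(C(=O)c4cc(O[Si](C(C)C)(C(C)C)C(C)C)ccc4NC=O)c(OC)c3OC)cn([Si](C(C)C)(C(C)C)C(C)C)c2c1 | intermediate
18 | dichlorotitanium 2,3-diolate of the 3-arylindoline (racemic, cis-fused, both sp3 centres lost in the same step) | COc1ccc2c(-c3c(OC)c(OC)c(C45O[Ti](Cl)(Cl)OC4Nc4ccc(O[Si](C(C)C)(C(C)C)C(C)C)cc45)c(OC)c3OC)cn([Si](C(C)C)(C(C)C)C(C)C)c2c1 | intermediate
19 | 6-methoxy-3-(2,3,5,6-tetramethoxy-4-(5-(triisopropylsilyloxy)-1H-indol-3-yl)phenyl)-1-(triisopropylsilyl)indole (key-step product) | COc1ccc2c(-c3c(OC)c(OC)c(-c4c[nH]c5ccc(O[Si](C(C)C)(C(C)C)C(C)C)cc45)c(OC)c3OC)cn([Si](C(C)C)(C(C)C)C(C)C)c2c1 | intermediate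
20 | 3-(2,3,5,6-tetramethoxy-4-(6-methoxy-1H-indol-3-yl)phenyl)-1H-indol-5-ol (CNP0234672.0) | COc1ccc2c(-c3c(OC)c(OC)c(-c4c[nH]c5ccc(O)cc45)c(OC)c3OC)c[nH]c2c1 | target

**Total step count:** 10
**Longest linear sequence:** 7 (steps 1, 2, 4, 7, 8, 9, 10)

**Steps most likely to fail**

1. **Step 9.**
   - Risk: the crowded ketone may be reduced to the carbinol or methylene level before it couples. The Lewis-acidic titanium and zinc chlorides may also strip the formyl group or a chelated ortho methyl ether.
   - Fallback, from 16 back to 19: C2 is brought in as a one-carbon ylide instead of a formyl group. Corey–Chaykovsky methylenation of 16 with dimethylsulfonium methylide (Me3SI, NaH, DMSO/THF) should give the 2,2-diaryloxirane F1. Catalytic PPTS in warm toluene should open this very electron-rich oxirane by Meinwald rearrangement to the diarylacetaldehyde F2. F2 condenses with the ortho amino group and loses water to give 19. The C2–C3 bond is then made by ylide addition, and the ring closes at N1–C2.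

2. **Step 4.**
   - Risk: addition to a carbonyl group deactivated by the neighbouring anilide may be slow. Warming to force it invites bromine–lithium scrambling between 8 and the brominated adduct 10, and base-induced breakdown of the N-methoxy amide.
   - Fallback, from 5, 15 and 9 back to 16: bromine is removed from the acylation and the order of the two ring C bonds is inverted. One equivalent of Br2 stops 5 at monobromide 6, which is now isolated. Suzuki–Miyaura coupling of 6 with 15 under the conditions of step 7 should give 6-methoxy-3-(2,3,5,6-tetramethoxyphenyl)-1-(triisopropylsilyl)indole F3. Directed ortho-metalation (n-BuLi, THF, 0 °C) removes the single ring C proton, which lies between two methoxy groups, while the silyl group shields C2 and C7 of the indole. This gives the ring C aryllithium F4. F4 adds to 9 to form the tetrahedral dilithium adduct F5, which releases 16 on quench. With no C–Br bond present the mixture can be warmed freely, and step 7 is no longer needed.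

3. **Step 7.**
   - Risk: protodeboronation of the indol-3-yl boronate in hot aqueous base may outrun oxidative addition and transmetalation at the doubly ortho-substituted bromide. The same base may erode the aryl silyl ether.
   - Fallback, from 14 and 11 back to 16: a base-free and water-free Negishi coupling with a zinc nucleophile made by another route. NBS in THF at −78 °C converts 14 into 3-bromo-6-methoxy-1-(triisopropylsilyl)indole F6. Treatment with t-BuLi (2 equiv, −78 °C) gives the configurationally stable 3-lithioindole F7, and ZnCl2 turns it into the indol-3-ylzinc chloride F8. F8 couples with 11 under Pd2(dba)3/SPhos in THF at 60 °C, conditions under which arylzinc halides tolerate a free aniline N–H.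

**Further compounds**
F1 | step 9 | 2-(2-amino-5-(triisopropylsilyloxy)phenyl)-2-(2,3,5,6-tetramethoxy-4-(6-methoxy-1-(triisopropylsilyl)indol-3-yl)phenyl)oxirane (racemic) | COc1ccc2c(-c3c(OC)c(OC)c(C4(c5cc(O[Si](C(C)C)(C(C)C)C(C)C)ccc5N)CO4)c(OC)c3OC)cn([Si](C(C)C)(C(C)C)C(C)C)c2c1
F2 | step 9 | 2-(2-amino-5-(triisopropylsilyloxy)phenyl)-2-(2,3,5,6-tetramethoxy-4-(6-methoxy-1-(triisopropylsilyl)indol-3-yl)phenyl)acetaldehyde (racemic) | COc1ccc2c(-c3c(OC)c(OC)c(C(C=O)c4cc(O[Si](C(C)C)(C(C)C)C(C)C)ccc4N)c(OC)c3OC)cn([Si](C(C)C)(C(C)C)C(C)C)c2c1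
F3 | step 4 | 6-methoxy-3-(2,3,5,6-tetramethoxyphenyl)-1-(triisopropylsilyl)indole | COc1ccc2c(-c3c(OC)c(OC)cc(OC)c3OC)cn([Si](C(C)C)(C(C)C)C(C)C)c2c1
F4 | step 4 | 2,3,5,6-tetramethoxy-4-(6-methoxy-1-(triisopropylsilyl)indol-3-yl)phenyllithium | COc1ccc2c(-c3c(OC)c(OC)c([Li])c(OC)c3OC)cn([Si](C(C)C)(C(C)C)C(C)C)c2c1
F5 | step 4 | tetrahedral dilithium adduct of F4 and 9 | [Li]OC(N(C)OC)(c1c(OC)c(OC)c(-c2cn([Si](C(C)C)(C(C)C)C(C)C)c3cc(OC)ccc23)c(OC)c1OC)c1cc(O[Si](C(C)C)(C(C)C)C(C)C)ccc1N[Li]
F6 | step 7 | 3-bromo-6-methoxy-1-(triisopropylsilyl)indole | COc1ccc2c(Br)cn([Si](C(C)C)(C(C)C)C(C)C)c2c1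
F7 | step 7 | 3-lithio-6-methoxy-1-(triisopropylsilyl)indole | COc1ccc2c([Li])cn([Si](C(C)C)(C(C)C)C(C)C)c2c1
F8 | step 7 | (6-methoxy-1-(triisopropylsilyl)indol-3-yl)zinc chloride | COc1ccc2c([Zn]Cl)cn([Si](C(C)C)(C(C)C)C(C)C)c2c1
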